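**Retrosynthetic overview**

1. The target is epigallocatechin-(4β→8)-epigallocatechin 3-O-gallate-(4β→8)-epigallocatechin. The last operations are hydrogenolysis, phenol desilylation and galloylation of the middle O3, which is kept apart as the only TBS ether.
2. The strategy rests on top ring A. It is a phloroglucinol ring (oxygen on C5, C7 and C8a, hydrogen on C6 and C8) fused to ring C through C4a–C8a. Cutting C4a–C8a, C5–C6 and C7–C8 turns it into three oxygen-bearing alkynes: an ethynyl ether on O1 (C8≡C8a), a siloxyalkyne on C4 (C4a≡C5) and triisopropylsiloxyacetylene (C6≡C7).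
3. The tethered diyne goes back to a terminal alkyne on C4 (acetylide oxidation–silylation, then a trichloroethylene-based ethynyl ether on O1). That alkyne comes from a Nicholas alkylation of C8 of the middle–bottom dimer.
4. The cobalt-complexed propargylic acetate comes from an Evans syn glycolate aldol on 3,4,5-tris(benzyloxy)benzaldehyde, which sets top C2 and C3. The dimer comes from two epigallocatechin derivatives by flavan-4-yl cation/C8 Friedel–Crafts coupling.
5. Ring order: rings A, B and C of the middle and bottom units come with epigallocatechin, and top ring B comes with the aldehyde. Top rings C and A are closed together, last, in one cycloaddition.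

Key step: step 19

Assumption: all three flavan units are read as 2R,3R with 4β→8 links, and the atoms of the open-chain top fragment carry the flavan numbers they will have after ring closure (O1, C2, C3, C4, C4a, C5, C8, C8a); "all-syn" means O1, O3 and the C4-aryl group lie on one face of the zigzag chain ring B–C2–C3–C4–C4a.

**Route**

Step 1
Reactants: 1 (−)-epigallocatechin
Product: 2 5,7,3',4',5'-penta-O-benzyl-(−)-epigallocatechin (3-OH free)
Conditions: BnBr (5.5 equiv), K2CO3, DMF, 0 °C → rt, Ar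
Reagents that add atoms: benzyl bromide, BrCc1ccccc1
Why: Williamson ether synthesis in which K2CO3 ionises only the five phenols, so the secondary 3-OH stays free and the mild base under argon avoids ring-C opening and C2 epimerisation.

Step 2
Reactants: 2 penta-O-benzylepigallocatechin
Product: 3 3,5,7,3',4',5'-hexa-O-benzyl-(−)-epigallocatechin (bottom unit)
Conditions: NaH, BnBr, Bu4NI (cat.), THF–DMF, 0 °C → rt
Reagents that add atoms: benzyl bromide, BrCc1ccccc1
Why: Williamson ether synthesis on the sodium alkoxide of the remaining 3-OH, with no stereocentre touched.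

Step 3
Reactants: 2 penta-O-benzylepigallocatechin
Product: 4 penta-O-benzyl-3-O-TBS-epigallocatechin
Conditions: TBSCl, imidazole, DMF, rt → 40 °C
Reagents that add atoms: tert-butyldimethylsilyl chloride, CC(C)(C)[Si](C)(C)Cl
Why: Imidazole-promoted silyl ether formation marks O3 of the future middle unit as the one oxygen that can later be released selectively for galloylation.

Step 4
Reactants: 4 penta-O-benzyl-3-O-TBS-epigallocatechin
Product: 5 4β-(2-ethoxyethoxy)-penta-O-benzyl-3-O-TBS-epigallocatechin (2,3-cis-3,4-trans)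
Conditions: DDQ (1.5 equiv), 2-ethoxyethanol (5 equiv), CH2Cl2, rt
Reagents that add atoms: 2-ethoxyethanol, CCOCCO
Why: DDQ benzylic oxidation abstracts hydride from C4 to give the ring-A-stabilised flavan-4-yl cation, which the alcohol captures opposite the axial 3-OTBS group and so sets the 4β configuration.

Step 5
Reactants: 5 4β-(2-ethoxyethoxy) electrophile; 3 hexa-O-benzylepigallocatechin
Product: 6 middle–bottom dimer, penta-O-benzyl-3-O-TBS-epigallocatechin-(4β→8)-hexa-O-benzylepigallocatechin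
Conditions: 3 (3 equiv), TMSOTf (0.2 equiv), CH2Cl2, −78 °C; Et3N quench; excess 3 recovered
Reagents that add atoms: none
Why: In this Lewis-acid Friedel–Crafts alkylation the flavan-4-yl cation from 5 is attacked by C8 of 3 (the more nucleophilic ring-A position) on the face trans to 3-OTBS, which sets C4 as 4β, while the excess of 3 holds back self-condensation of 5.

Step 6
Reactants: 7 (S)-4-benzyl-1,3-oxazolidin-2-one; 8 benzyloxyacetyl chloride
Product: 9 (S)-4-benzyl-3-(benzyloxyacetyl)oxazolidin-2-one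
Conditions: Et3N, DMAP (cat.), CH2Cl2, 0 °C → rt
Reagents that add atoms: none
Why: DMAP-catalysed N-acylation of the oxazolidinone by an acid chloride is a standard way to load the auxiliary.

Step 7
Reactants: 9 N-(benzyloxyacetyl)oxazolidinone; 10 3,4,5-tris(benzyloxy)benzaldehyde
Product: 12 syn aldol adduct (2S,3R)-2-benzyloxy-3-hydroxy-3-[3,4,5-tris(benzyloxy)phenyl]propanoyl imide of 7, via Z-dibutylboron enolate 11 (not isolated)
Conditions: Bu2BOTf, Et3N, CH2Cl2, −78 → 0 °C; 10, −78 → 0 °C; pH 7 buffer, MeOH, H2O2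
Reagents that add atoms: none
Why: In the Evans syn aldol reaction the Z-boron enolate reacts through a Zimmerman–Traxler chair on the face left open by the benzyl group of the (S)-auxiliary, which sets (2S,3R) (future top C3 and C2, syn, hence 2,3-cis once O1 is in the ring) and delivers O3 benzylated and O1 free.

Step 8
Reactants: 12 syn aldol adduct
Product: 13 (2S,3R)-2-benzyloxy-3-hydroxy-N-methoxy-N-methyl-3-[3,4,5-tris(benzyloxy)phenyl]propanamide
Conditions: MeONHMe·HCl, AlMe3, THF, −10 °C → rt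
Reagents that add atoms: N,O-dimethylhydroxylamine hydrochloride, CNOC.Cl
Why: Weinreb amide formation by aluminium amide transamination is assisted by the free β-hydroxyl, releases the auxiliary and does not epimerise the α-alkoxy centre.

Step 9
Reactants: 13 Weinreb amide
Product: 14 3-O-triethylsilyl ether of 13
Conditions: TESCl, imidazole, CH2Cl2, 0 °C → rt
Reagents that add atoms: triethylsilyl chloride, CC[Si](Cl)(CC)CC
Why: Silyl ether protection puts on O1 a group that survives hydride, Grignard and low-temperature BF3 conditions and is more acid-labile than the hindered TBS ether of 6.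

Step 10
Reactants: 14 TES-protected Weinreb amide
Product: 15 (2S,3R)-2-benzyloxy-3-(triethylsilyloxy)-3-[3,4,5-tris(benzyloxy)phenyl]propanal
Conditions: i-Bu2AlH, THF, −78 °C; used crude
Reagents that add atoms: none
Why: In the Weinreb amide reduction the chelated tetrahedral intermediate persists until work-up, so reduction stops at the aldehyde, which is used without chromatography to avoid α-epimerisation.

Step 11
Reactants: 15 aldehyde; 16 ethynylmagnesium bromide
Product: 18 (4R,5R)-4-benzyloxy-5-(triethylsilyloxy)-5-[3,4,5-tris(benzyloxy)phenyl]pent-1-yn-3-yl acetate (both C3 epimers), via bromomagnesium alkoxide 17 (not isolated)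
Conditions: HC≡CMgBr, THF, −78 → 0 °C; then Ac2O, DMAP (cat.), 0 °C → rt
Reagents that add atoms: acetic anhydride, CC(=O)OC(C)=O
Why: Grignard 1,2-addition followed by in-situ O-acylation gives the propargylic acetate, and the epimer mixture at the carbinol carbon (future C4) does not matter because this centre is ionised in step 13.

Step 12
Reactants: 18 propargylic acetate
Product: 19 Co2(CO)6 complex of 18
Conditions: Co2(CO)8, CH2Cl2, rt
Reagents that add atoms: dicobalt octacarbonyl, O=C=[Co](=C=O)(=C=O)(=C=O)[Co](=C=O)(=C=O)(=C=O)=C=O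
Why: Terminal alkynes displace two CO ligands from Co2(CO)8 at room temperature to give chromatographically stable dicobalt hexacarbonyl complexes.

Step 13
Reactants: 19 cobalt-complexed acetate; 6 middle–bottom dimer
Product: 21 dimer bearing on C8 of its upper unit the all-syn open chain C4(H)(Co2(CO)6-ethynyl)–C3(OBn)–C2(OTES)(ring B), via cobalt-stabilised propargylic cation 20 (not isolated)
Conditions: BF3·OEt2, 2,6-di-tert-butyl-4-methylpyridine, CH2Cl2, −78 → −30 °C
Reagents that add atoms: none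
Why: In the Nicholas reaction BF3 ionises the acetate to cation 20, which alkylates C8 of the upper unit of 6 (the position at which such dimers are extended by carbocations), the hindered pyridine takes up the proton, and the new C4 centre is set by 1,2-induction from C3 in a Felkin-type rotamer (C3–C2 bond perpendicular to the cation plane, C3–H toward the cobalt cluster, arene entering opposite C2) that gives the C3/C4-syn chain, later 3,4-trans in ring C.

Step 14
Reactants: 21 cobalt complex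
Product: 22 terminal alkyne (C4–C4a≡C5–H) with O1–TES and middle O3–TBS
Conditions: N-methylmorpholine N-oxide (excess), CH2Cl2, 0 °C → rt
Reagents that add atoms: none
Why: Oxidative decomplexation with an amine N-oxide removes the CO ligands as CO2 and frees the alkyne without the strong one-electron oxidants that would attack the electron-rich rings.

Step 15
Reactants: 22 TES ether
Product: 23 C2-alcohol (O1–H) with terminal alkyne on C4
Conditions: PPTS (cat.), MeOH–CH2Cl2, 0 °C → rt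
Reagents that add atoms: none
Why: Acid-catalysed methanolysis cleaves the TES ether much faster than the hindered secondary TBS ether, and it is done now because no later unmasking would spare a siloxyalkyne.

Step 16
Reactants: 23 hydroxy alkyne
Product: 25 hydroxy siloxyalkyne (C4–C4a≡C5–OTIPS, O1–H), via dilithium ynolate alkoxide 24 (not isolated)
Conditions: n-BuLi (2.05 equiv), THF, −78 °C; t-BuOOLi (from t-BuOOH and LiN(SiMe3)2), −78 → 0 °C; TIPSCl (1.1 equiv), −78 → 0 °C; NaHCO3 aq; Et3N-washed silica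
Reagents that add atoms: lithium tert-butyl peroxide, CC(C)(C)O[O-].[Li+]; triisopropylsilyl chloride, CC(C)[Si](Cl)(C(C)C)C(C)C
Why: In this acetylide oxidation the acetylide carbon attacks the O–O bond of lithium tert-butyl peroxide to give the ynolate, the bulky silyl chloride takes the ynolate on oxygen while hindered lithium alkoxides (O1 and the t-BuOLi formed alongside) stay unsilylated, and the acetylide charge guards C4–H against deprotonation so C4 is not scrambled.

Step 17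
Reactants: 25 hydroxy siloxyalkyne; 26 trichloroethylene
Product: 29 diyne precursor (O1–C8a≡C8–H and C4–C4a≡C5–OTIPS on the all-syn chain), via dichlorovinyl ether 27 (not isolated), via lithium alkoxyacetylide 28 (not isolated)
Conditions: KH, THF, 0 °C; 26, −50 °C → rt; then n-BuLi (2.5 equiv), −78 °C; MeOH, −78 °C; NaHCO3 aq; product kept at or below 0 °C and used at once
Reagents that add atoms: none
Why: This is the dichlorovinyl ether route to alkynyl ethers, in which the potassium alkoxide adds anti to dichloroacetylene formed in situ, n-BuLi eliminates HCl and exchanges the last chlorine for lithium, and methanol protonates the acetylide; TIPS on oxygen resists n-BuLi at −78 °C as it does on phenols, and no bond to C2 is broken.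

Step 18
Reactants: 30 acetylene
Product: 32 triisopropylsiloxyacetylene, via lithium ethynolate 31 (not isolated)
Conditions: acetylene (excess, saturated THF), n-BuLi, −78 °C; t-BuOOLi (from t-BuOOH and LiN(SiMe3)2), −78 → −10 °C; TIPSOTf, −78 → 0 °C; distilled under reduced pressure, stored cold
Reagents that add atoms: lithium tert-butyl peroxide, CC(C)(C)O[O-].[Li+]; triisopropylsilyl triflate, CC(C)[Si](OS(=O)(=O)C(F)(F)F)(C(C)C)C(C)C
Why: The same acetylide oxidation–O-silylation is used, with excess acetylene holding back disproportionation of HC≡CLi and the hard, bulky silyl triflate favouring capture on oxygen and slowing silyl transfer to the silylketene.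

Step 19
Reactants: 29 diyne precursor; 32 triisopropylsiloxyacetylene
Product: 33 protected trimer with top rings C and A closed (top 5,7-bis-OTIPS, middle 3-OTBS, all other oxygens benzylated)
Conditions: [Rh(cod)2]BF4 (10 mol %), rac-BINAP (10 mol %), pre-activated with H2, CH2Cl2, rt; 32 (3 equiv) added slowly by syringe pump
Reagents that add atoms: none
Why: Proposed new method: the cationic monovalent rhodium–BINAP fragment should bind the two tethered alkynes of 29 and couple them oxidatively through C4a and C8a to a rhodacyclopentadiene with rhodium on C5 and C8, after which 32 inserts and reductive elimination forms C5–C6 and C7–C8 and frees the catalyst. The closest known reaction type is the cationic rhodium/BINAP [2+2+2] cycloaddition of tethered 1,6- and 1,7-diynes with monoalkynes, which tolerates ethynyl ethers, but a union of three oxygen-bearing alkynes has not been shown. Ring C closes in the oxidative coupling as the six-membered ring spanned by the four-atom tether O1–C2–C3–C4 (1,7-diyne mode), and ring A closes as the new benzene ring on reductive elimination. No stereocentre is created, C2, C3 and C4 are sp3 bystanders under neutral conditions, and racemic ligand is used so that whichever antipode fits the chiral diyne carries the turnover. The step needs the 1,3,5-oxygen pattern, with the siloxy carbon of 32 (C7) bonded to C8 and its CH (C6) bonded to C5: this is the head-to-tail mode in which every new bond joins an oxygen-bearing alkyne carbon to a β-carbon, and it also keeps the bulky OTIPS of 32 beside the unsubstituted C8–H and away from the OTIPS on C5. Cross- over self-reaction should follow from the crowding around 29, which blocks diyne dimerisation, and from slow addition of 32, while room temperature stays below the onset of [3,3] rearrangement and retro-ene cleavage of the secondary benzylic ethynyl ether.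

Step 20
Reactants: 33 protected trimer
Product: 34 trimer with free middle 3-OH
Conditions: 48% aq HF, MeCN–CH2Cl2, 0 °C → rt
Reagents that add atoms: none
Why: Under acidic fluoride conditions an alkyl TBS ether is cleaved well ahead of aryl TIPS ethers, so only the middle O3 is released.

Step 21
Reactants: 35 3,4,5-tris(benzyloxy)benzoic acid
Product: 36 3,4,5-tris(benzyloxy)benzoyl chloride
Conditions: (COCl)2, DMF (cat.), CH2Cl2, 0 °C → rt
Reagents that add atoms: oxalyl chloride, O=C(Cl)C(=O)Cl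
Why: Acid chloride formation through the Vilsmeier-type chloroiminium species is neutral enough for the benzyl ethers.

Step 22
Reactants: 34 middle 3-alcohol; 36 tribenzylgalloyl chloride
Product: 37 protected trimer 3-O-(tri-O-benzylgalloyl) ester on the middle unit
Conditions: 36 (5 equiv), DMAP, Et3N, CH2Cl2, rt → 40 °C
Reagents that add atoms: none
Why: DMAP-catalysed acyl transfer from an excess of acid chloride drives esterification of the single, hindered free hydroxyl with retention at C3.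

Step 23
Reactants: 37 protected gallate
Product: 38 gallate with free top 5-OH and 7-OH
Conditions: Bu4NF, AcOH, THF, 0 °C
Reagents that add atoms: none
Why: Fluoride cleaves aryl silyl ethers rapidly, and the acetic acid buffer keeps the phenoxides from attacking the gallate ester.

Step 24
Reactants: 38 octadeca-O-benzyl trimer gallate
Product: 39 target, epigallocatechin-(4β→8)-epigallocatechin 3-O-gallate-(4β→8)-epigallocatechin
Conditions: H2 (1 atm), Pd(OH)2/C, THF–MeOH–H2O, rt; filtered under Ar, lyophilised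
Reagents that add atoms: none
Why: Catalytic hydrogenolysis removes all eighteen benzyl ethers under neutral conditions that leave the ester, the interflavan bonds and every stereocentre untouched.

**Compound list**

1 | (−)-epigallocatechin | O[C@@H]1Cc2c(O)cc(O)cc2O[C@@H]1c1cc(O)c(O)c(O)c1 | starting material
2 | 5,7,3',4',5'-penta-O-benzyl-(−)-epigallocatechin | O[C@@H]1Cc2c(OCc9ccccc9)cc(OCc9ccccc9)cc2O[C@@H]1c1cc(OCc9ccccc9)c(OCc9ccccc9)c(OCc9ccccc9)c1 | intermediate
3 | 3,5,7,3',4',5'-hexa-O-benzyl-(−)-epigallocatechin | C(c9ccccc9)O[C@@H]1Cc2c(OCc9ccccc9)cc(OCc9ccccc9)cc2O[C@@H]1c1cc(OCc9ccccc9)c(OCc9ccccc9)c(OCc9ccccc9)c1 | intermediate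
4 | penta-O-benzyl-3-O-TBS-epigallocatechin | CC(C)(C)[Si](C)(C)O[C@@H]1Cc2c(OCc9ccccc9)cc(OCc9ccccc9)cc2O[C@@H]1c1cc(OCc9ccccc9)c(OCc9ccccc9)c(OCc9ccccc9)c1 | intermediate
5 | 4β-(2-ethoxyethoxy)-penta-O-benzyl-3-O-TBS-epigallocatechin | CC(C)(C)[Si](C)(C)O[C@@H]1[C@@H](OCCOCC)c2c(OCc9ccccc9)cc(OCc9ccccc9)cc2O[C@@H]1c1cc(OCc9ccccc9)c(OCc9ccccc9)c(OCc9ccccc9)c1 | intermediate
6 | middle–bottom dimer, 3-O-TBS upper unit (4β→8) hexabenzyl lower unit | CC(C)(C)[Si](C)(C)O[C@@H]1[C@@H](c2c(OCc9ccccc9)cc(OCc9ccccc9)c3c2O[C@H](c2cc(OCc9ccccc9)c(OCc9ccccc9)c(OCc9ccccc9)c2)[C@H](OCc9ccccc9)C3)c2c(OCc9ccccc9)cc(OCc9ccccc9)cc2O[C@@H]1c1cc(OCc9ccccc9)c(OCc9ccccc9)c(OCc9ccccc9)c1 | intermediate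
7 | (S)-4-benzyl-1,3-oxazolidin-2-one | O=C1N[C@@H](Cc2ccccc2)CO1 | starting material
8 | benzyloxyacetyl chloride | O=C(Cl)COCc1ccccc1 | starting material
9 | (S)-4-benzyl-3-(benzyloxyacetyl)oxazolidin-2-one | O=C(COCc1ccccc1)N1[C@@H](Cc2ccccc2)COC1=O | intermediate
10 | 3,4,5-tris(benzyloxy)benzaldehyde | O=Cc1cc(OCc2ccccc2)c(OCc2ccccc2)c(OCc2ccccc2)c1 | starting material
11 | Z-dibutylboron enolate of 9 | CCCCB(CCCC)O/C(=C\OCc1ccccc1)N1[C@@H](Cc2ccccc2)COC1=O | intermediate
12 | (2S,3R) syn aldol imide | O=C([C@@H](OCc9ccccc9)[C@@H](c1cc(OCc9ccccc9)c(OCc9ccccc9)c(OCc9ccccc9)c1)O)N1[C@@H](Cc2ccccc2)COC1=O | intermediate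
13 | (2S,3R) Weinreb amide | CON(C)C(=O)[C@@H](OCc9ccccc9)[C@@H](c1cc(OCc9ccccc9)c(OCc9ccccc9)c(OCc9ccccc9)c1)O | intermediate
14 | TES ether of 13 | CON(C)C(=O)[C@@H](OCc9ccccc9)[C@@H](c1cc(OCc9ccccc9)c(OCc9ccccc9)c(OCc9ccccc9)c1)O[Si](CC)(CC)CC | intermediate
15 | (2S,3R)-2-benzyloxy-3-(triethylsilyloxy)-3-arylpropanal | O=C[C@@H](OCc9ccccc9)[C@@H](c1cc(OCc9ccccc9)c(OCc9ccccc9)c(OCc9ccccc9)c1)O[Si](CC)(CC)CC | intermediate
16 | ethynylmagnesium bromide | C#C[Mg]Br | starting material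
17 | bromomagnesium propargylic alkoxide (carbinol epimers) | C#CC(O[Mg]Br)[C@@H](OCc9ccccc9)[C@@H](c1cc(OCc9ccccc9)c(OCc9ccccc9)c(OCc9ccccc9)c1)O[Si](CC)(CC)CC | intermediate
18 | (4R,5R) propargylic acetate (C3 epimers) | C#CC(OC(C)=O)[C@@H](OCc9ccccc9)[C@@H](c1cc(OCc9ccccc9)c(OCc9ccccc9)c(OCc9ccccc9)c1)O[Si](CC)(CC)CC | intermediate
19 | Co2(CO)6 complex of 18 | [CH]12[Co]3(=C=O)(=C=O)(=C=O)[Co]1(=C=O)(=C=O)(=C=O)C23C(OC(C)=O)[C@@H](OCc9ccccc9)[C@@H](c4cc(OCc9ccccc9)c(OCc9ccccc9)c(OCc9ccccc9)c4)O[Si](CC)(CC)CC | intermediate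
20 | Co2(CO)6-stabilised propargylic cation, acetoxytrifluoroborate salt | [CH]12[Co]3(=C=O)(=C=O)(=C=O)[Co]1(=C=O)(=C=O)(=C=O)C23[CH+][C@@H](OCc9ccccc9)[C@@H](c4cc(OCc9ccccc9)c(OCc9ccccc9)c(OCc9ccccc9)c4)O[Si](CC)(CC)CC.CC(=O)O[B-](F)(F)F | intermediate
21 | Nicholas product, cobalt-complexed all-syn chain on C8 of the upper unit of 6 | CC(C)(C)[Si](C)(C)O[C@@H]1[C@@H](c2c(OCc9ccccc9)cc(OCc9ccccc9)c3c2O[C@H](c2cc(OCc9ccccc9)c(OCc9ccccc9)c(OCc9ccccc9)c2)[C@H](OCc9ccccc9)C3)c2c(OCc9ccccc9)cc(OCc9ccccc9)c([C@@H](C%10%11[Co]%12(=C=O)(=C=O)(=C=O)[Co]%10(=C=O)(=C=O)(=C=O)[CH]%11%12)[C@@H](OCc9ccccc9)[C@@H](c4cc(OCc9ccccc9)c(OCc9ccccc9)c(OCc9ccccc9)c4)O[Si](CC)(CC)CC)c2O[C@@H]1c1cc(OCc9ccccc9)c(OCc9ccccc9)c(OCc9ccccc9)c1 | intermediate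
22 | decomplexed terminal alkyne, O1–TES | CC(C)(C)[Si](C)(C)O[C@@H]1[C@@H](c2c(OCc9ccccc9)cc(OCc9ccccc9)c3c2O[C@H](c2cc(OCc9ccccc9)c(OCc9ccccc9)c(OCc9ccccc9)c2)[C@H](OCc9ccccc9)C3)c2c(OCc9ccccc9)cc(OCc9ccccc9)c([C@@H](C#C)[C@@H](OCc9ccccc9)[C@@H](c4cc(OCc9ccccc9)c(OCc9ccccc9)c(OCc9ccccc9)c4)O[Si](CC)(CC)CC)c2O[C@@H]1c1cc(OCc9ccccc9)c(OCc9ccccc9)c(OCc9ccccc9)c1 | intermediate
23 | terminal alkyne, O1–H | CC(C)(C)[Si](C)(C)O[C@@H]1[C@@H](c2c(OCc9ccccc9)cc(OCc9ccccc9)c3c2O[C@H](c2cc(OCc9ccccc9)c(OCc9ccccc9)c(OCc9ccccc9)c2)[C@H](OCc9ccccc9)C3)c2c(OCc9ccccc9)cc(OCc9ccccc9)c([C@@H](C#C)[C@@H](OCc9ccccc9)[C@@H](c4cc(OCc9ccccc9)c(OCc9ccccc9)c(OCc9ccccc9)c4)O)c2O[C@@H]1c1cc(OCc9ccccc9)c(OCc9ccccc9)c(OCc9ccccc9)c1 | intermediate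
24 | dilithium ynolate alkoxide | CC(C)(C)[Si](C)(C)O[C@@H]1[C@@H](c2c(OCc9ccccc9)cc(OCc9ccccc9)c3c2O[C@H](c2cc(OCc9ccccc9)c(OCc9ccccc9)c(OCc9ccccc9)c2)[C@H](OCc9ccccc9)C3)c2c(OCc9ccccc9)cc(OCc9ccccc9)c([C@@H](C#C[O-])[C@@H](OCc9ccccc9)[C@@H](c4cc(OCc9ccccc9)c(OCc9ccccc9)c(OCc9ccccc9)c4)[O-])c2O[C@@H]1c1cc(OCc9ccccc9)c(OCc9ccccc9)c(OCc9ccccc9)c1.[Li+].[Li+] | intermediate
25 | hydroxy siloxyalkyne | CC(C)(C)[Si](C)(C)O[C@@H]1[C@@H](c2c(OCc9ccccc9)cc(OCc9ccccc9)c3c2O[C@H](c2cc(OCc9ccccc9)c(OCc9ccccc9)c(OCc9ccccc9)c2)[C@H](OCc9ccccc9)C3)c2c(OCc9ccccc9)cc(OCc9ccccc9)c([C@@H](C#CO[Si](C(C)C)(C(C)C)C(C)C)[C@@H](OCc9ccccc9)[C@@H](c4cc(OCc9ccccc9)c(OCc9ccccc9)c(OCc9ccccc9)c4)O)c2O[C@@H]1c1cc(OCc9ccccc9)c(OCc9ccccc9)c(OCc9ccccc9)c1 | intermediate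
26 | trichloroethylene | ClC=C(Cl)Cl | starting material
27 | (E)-1,2-dichlorovinyl ether on O1 | CC(C)(C)[Si](C)(C)O[C@@H]1[C@@H](c2c(OCc9ccccc9)cc(OCc9ccccc9)c3c2O[C@H](c2cc(OCc9ccccc9)c(OCc9ccccc9)c(OCc9ccccc9)c2)[C@H](OCc9ccccc9)C3)c2c(OCc9ccccc9)cc(OCc9ccccc9)c([C@@H](C#CO[Si](C(C)C)(C(C)C)C(C)C)[C@@H](OCc9ccccc9)[C@@H](c4cc(OCc9ccccc9)c(OCc9ccccc9)c(OCc9ccccc9)c4)O/C(Cl)=C\Cl)c2O[C@@H]1c1cc(OCc9ccccc9)c(OCc9ccccc9)c(OCc9ccccc9)c1 | intermediate
28 | lithium alkoxyacetylide (C8–Li) | CC(C)(C)[Si](C)(C)O[C@@H]1[C@@H](c2c(OCc9ccccc9)cc(OCc9ccccc9)c3c2O[C@H](c2cc(OCc9ccccc9)c(OCc9ccccc9)c(OCc9ccccc9)c2)[C@H](OCc9ccccc9)C3)c2c(OCc9ccccc9)cc(OCc9ccccc9)c([C@@H](C#CO[Si](C(C)C)(C(C)C)C(C)C)[C@@H](OCc9ccccc9)[C@@H](c4cc(OCc9ccccc9)c(OCc9ccccc9)c(OCc9ccccc9)c4)OC#C[Li])c2O[C@@H]1c1cc(OCc9ccccc9)c(OCc9ccccc9)c(OCc9ccccc9)c1 | intermediate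
29 | diyne precursor of the key step | CC(C)(C)[Si](C)(C)O[C@@H]1[C@@H](c2c(OCc9ccccc9)cc(OCc9ccccc9)c3c2O[C@H](c2cc(OCc9ccccc9)c(OCc9ccccc9)c(OCc9ccccc9)c2)[C@H](OCc9ccccc9)C3)c2c(OCc9ccccc9)cc(OCc9ccccc9)c([C@@H](C#CO[Si](C(C)C)(C(C)C)C(C)C)[C@@H](OCc9ccccc9)[C@@H](c4cc(OCc9ccccc9)c(OCc9ccccc9)c(OCc9ccccc9)c4)OC#C)c2O[C@@H]1c1cc(OCc9ccccc9)c(OCc9ccccc9)c(OCc9ccccc9)c1 | intermediate
30 | acetylene | C#C | starting material
31 | lithium ethynolate | C#C[O-].[Li+] | intermediate
32 | triisopropylsiloxyacetylene | C#CO[Si](C(C)C)(C(C)C)C(C)C | intermediate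
33 | protected trimer, top 5,7-bis-OTIPS, middle 3-OTBS | CC(C)(C)[Si](C)(C)O[C@@H]1[C@@H](c2c(OCc9ccccc9)cc(OCc9ccccc9)c3c2O[C@H](c2cc(OCc9ccccc9)c(OCc9ccccc9)c(OCc9ccccc9)c2)[C@H](OCc9ccccc9)C3)c2c(OCc9ccccc9)cc(OCc9ccccc9)c([C@H]3c4c(O[Si](C(C)C)(C(C)C)C(C)C)cc(O[Si](C(C)C)(C(C)C)C(C)C)cc4O[C@H](c4cc(OCc9ccccc9)c(OCc9ccccc9)c(OCc9ccccc9)c4)[C@@H]3OCc9ccccc9)c2O[C@@H]1c1cc(OCc9ccccc9)c(OCc9ccccc9)c(OCc9ccccc9)c1 | intermediate
34 | trimer with free middle 3-OH | O[C@@H]1[C@@H](c2c(OCc9ccccc9)cc(OCc9ccccc9)c3c2O[C@H](c2cc(OCc9ccccc9)c(OCc9ccccc9)c(OCc9ccccc9)c2)[C@H](OCc9ccccc9)C3)c2c(OCc9ccccc9)cc(OCc9ccccc9)c([C@H]3c4c(O[Si](C(C)C)(C(C)C)C(C)C)cc(O[Si](C(C)C)(C(C)C)C(C)C)cc4O[C@H](c4cc(OCc9ccccc9)c(OCc9ccccc9)c(OCc9ccccc9)c4)[C@@H]3OCc9ccccc9)c2O[C@@H]1c1cc(OCc9ccccc9)c(OCc9ccccc9)c(OCc9ccccc9)c1 | intermediate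
35 | 3,4,5-tris(benzyloxy)benzoic acid | O=C(O)c1cc(OCc9ccccc9)c(OCc9ccccc9)c(OCc9ccccc9)c1 | starting material
36 | 3,4,5-tris(benzyloxy)benzoyl chloride | O=C(Cl)c1cc(OCc9ccccc9)c(OCc9ccccc9)c(OCc9ccccc9)c1 | intermediate
37 | protected trimer middle 3-O-(tribenzylgalloyl) ester | O=C(O[C@@H]1[C@@H](c2c(OCc9ccccc9)cc(OCc9ccccc9)c3c2O[C@H](c2cc(OCc9ccccc9)c(OCc9ccccc9)c(OCc9ccccc9)c2)[C@H](OCc9ccccc9)C3)c2c(OCc9ccccc9)cc(OCc9ccccc9)c([C@H]3c4c(O[Si](C(C)C)(C(C)C)C(C)C)cc(O[Si](C(C)C)(C(C)C)C(C)C)cc4O[C@H](c4cc(OCc9ccccc9)c(OCc9ccccc9)c(OCc9ccccc9)c4)[C@@H]3OCc9ccccc9)c2O[C@@H]1c1cc(OCc9ccccc9)c(OCc9ccccc9)c(OCc9ccccc9)c1)c1cc(OCc9ccccc9)c(OCc9ccccc9)c(OCc9ccccc9)c1 | intermediate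
38 | gallate with free top 5-OH and 7-OH | O=C(O[C@@H]1[C@@H](c2c(OCc9ccccc9)cc(OCc9ccccc9)c3c2O[C@H](c2cc(OCc9ccccc9)c(OCc9ccccc9)c(OCc9ccccc9)c2)[C@H](OCc9ccccc9)C3)c2c(OCc9ccccc9)cc(OCc9ccccc9)c([C@H]3c4c(O)cc(O)cc4O[C@H](c4cc(OCc9ccccc9)c(OCc9ccccc9)c(OCc9ccccc9)c4)[C@@H]3OCc9ccccc9)c2O[C@@H]1c1cc(OCc9ccccc9)c(OCc9ccccc9)c(OCc9ccccc9)c1)c1cc(OCc9ccccc9)c(OCc9ccccc9)c(OCc9ccccc9)c1 | intermediate
39 | CNP0278699.1, epigallocatechin-(4β→8)-epigallocatechin 3-O-gallate-(4β→8)-epigallocatechin | O=C(O[C@@H]1[C@@H](c2c(O)cc(O)c3c2O[C@H](c2cc(O)c(O)c(O)c2)[C@H](O)C3)c2c(O)cc(O)c([C@H]3c4c(O)cc(O)cc4O[C@H](c4cc(O)c(O)c(O)c4)[C@@H]3O)c2O[C@@H]1c1cc(O)c(O)c(O)c1)c1cc(O)c(O)c(O)c1 | target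

**Step count**

Total step count: 24. Longest linear sequence: 17 steps (6–17, 19, 20, 22–24).

**Steps most likely to fail**

Step 19 (the step beyond known chemistry).
- What may go wrong: the oxidative coupling of the hindered 1,7-diyne may be outrun by self-trimerisation of the siloxyacetylene. The cationic rhodium may be tied up by the many arenes and ethers. The third alkyne may insert in the reverse sense. The benzylic ethynyl ether may rearrange before it is consumed.
- Fallback (known chemistry, no cycloaddition): the top unit is brought in as an intact flavan. The detour sets out from 3 and 6.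
- DDQ oxidation of 3 in the presence of 2-ethoxyethanol gives 3,5,7,3',4',5'-hexa-O-benzyl-4β-(2-ethoxyethoxy)epigallocatechin F1.
- TMSOTf-promoted Friedel–Crafts coupling of F1 with an excess of dimer 6 at −78 °C gives the perbenzylated 4β→8,4β→8 trimer carrying the middle 3-O-TBS group F2.
- Aqueous HF gives the middle-unit 3-alcohol F3, and acylation with 36 gives the perbenzylated middle 3-O-gallate F4.
- Hydrogenolysis over Pd(OH)2/C rejoins the route at target 39.

Step 13.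
- What may go wrong: facial selectivity at C4 of the open-chain cation may be poor. The cation may be lost to intramolecular Friedel–Crafts closure by ring B. Alkylation may stray to a C6 position of the crowded dimer.
- Fallback: substrate control through cobalt is replaced by catalyst control.
- The uncomplexed acetate 18 and dimer 6 are joined by copper-catalysed asymmetric propargylic substitution ([Cu(MeCN)4]BF4, a chiral Ph-pybox ligand, i-Pr2NEt, MeOH–CH2Cl2, 0 °C).
- Both epimers of 18 converge on one planar copper allenylidene, and the ligand antipode is chosen to direct the arene to the required face of C4.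
- The detour sets out from 18 and 6, skips steps 12 and 14, and rejoins the route at 22. It passes through no compound outside the list (F0).

Step 17.
- What may go wrong: silyl transfer from the ynol oxygen to the potassium alkoxide, attack of butyllithium at silicon, or lithiation at C4 during the chlorine–lithium exchange would each destroy the siloxyalkyne.
- Fallback: a two-carbon donor is used that needs only an E2 elimination by a hindered amide base and no alkyllithium.
- From 25, KH and (Z)-1,2-dichloroethene (chloroacetylene formed in situ, anti addition of the alkoxide) give the (Z)-2-chlorovinyl ether on O1 F5.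
- LiN(i-Pr)2 (2.5 equiv, THF, −78 °C) removes HCl anti-periplanar, and methanol protonates the acetylide. This rejoins the route at 29.

**Further compounds**

F1 | step 19 | 3,5,7,3',4',5'-hexa-O-benzyl-4β-(2-ethoxyethoxy)epigallocatechin | C(c9ccccc9)O[C@@H]1[C@@H](OCCOCC)c2c(OCc9ccccc9)cc(OCc9ccccc9)cc2O[C@@H]1c1cc(OCc9ccccc9)c(OCc9ccccc9)c(OCc9ccccc9)c1
F2 | step 19 | perbenzylated trimer with middle 3-O-TBS | CC(C)(C)[Si](C)(C)O[C@@H]1[C@@H](c2c(OCc9ccccc9)cc(OCc9ccccc9)c3c2O[C@H](c2cc(OCc9ccccc9)c(OCc9ccccc9)c(OCc9ccccc9)c2)[C@H](OCc9ccccc9)C3)c2c(OCc9ccccc9)cc(OCc9ccccc9)c([C@H]3c4c(OCc9ccccc9)cc(OCc9ccccc9)cc4O[C@H](c4cc(OCc9ccccc9)c(OCc9ccccc9)c(OCc9ccccc9)c4)[C@@H]3OCc9ccccc9)c2O[C@@H]1c1cc(OCc9ccccc9)c(OCc9ccccc9)c(OCc9ccccc9)c1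
F3 | step 19 | perbenzylated trimer with free middle 3-OH | O[C@@H]1[C@@H](c2c(OCc9ccccc9)cc(OCc9ccccc9)c3c2O[C@H](c2cc(OCc9ccccc9)c(OCc9ccccc9)c(OCc9ccccc9)c2)[C@H](OCc9ccccc9)C3)c2c(OCc9ccccc9)cc(OCc9ccccc9)c([C@H]3c4c(OCc9ccccc9)cc(OCc9ccccc9)cc4O[C@H](c4cc(OCc9ccccc9)c(OCc9ccccc9)c(OCc9ccccc9)c4)[C@@H]3OCc9ccccc9)c2O[C@@H]1c1cc(OCc9ccccc9)c(OCc9ccccc9)c(OCc9ccccc9)c1
F4 | step 19 | perbenzylated trimer middle 3-O-(tribenzylgalloyl) ester | O=C(O[C@@H]1[C@@H](c2c(OCc9ccccc9)cc(OCc9ccccc9)c3c2O[C@H](c2cc(OCc9ccccc9)c(OCc9ccccc9)c(OCc9ccccc9)c2)[C@H](OCc9ccccc9)C3)c2c(OCc9ccccc9)cc(OCc9ccccc9)c([C@H]3c4c(OCc9ccccc9)cc(OCc9ccccc9)cc4O[C@H](c4cc(OCc9ccccc9)c(OCc9ccccc9)c(OCc9ccccc9)c4)[C@@H]3OCc9ccccc9)c2O[C@@H]1c1cc(OCc9ccccc9)c(OCc9ccccc9)c(OCc9ccccc9)c1)c1cc(OCc9ccccc9)c(OCc9ccccc9)c(OCc9ccccc9)c1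
F0 | step 13 | none | none
F5 | step 17 | (Z)-2-chlorovinyl ether on O1 of 25 | CC(C)(C)[Si](C)(C)O[C@@H]1[C@@H](c2c(OCc9ccccc9)cc(OCc9ccccc9)c3c2O[C@H](c2cc(OCc9ccccc9)c(OCc9ccccc9)c(OCc9ccccc9)c2)[C@H](OCc9ccccc9)C3)c2c(OCc9ccccc9)cc(OCc9ccccc9)c([C@@H](C#CO[Si](C(C)C)(C(C)C)C(C)C)[C@@H](OCc9ccccc9)[C@@H](c4cc(OCc9ccccc9)c(OCc9ccccc9)c(OCc9ccccc9)c4)O/C=C\Cl)c2O[C@@H]1c1cc(OCc9ccccc9)c(OCc9ccccc9)c(OCc9ccccc9)c1
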